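**Retrosynthetic overview**
- Target 8 comes from tertiary allylic alcohol 5 by an oxidative 1,3-transposition: a new C3–O bond is made, the C1–O bond is lost, and the alkene moves into conjugation (key step).
- Alcohol 5 comes from 1,2-addition of nonadecylmagnesium bromide 3 (made from bromide 1) to cyclohex-2-en-1-one 2.
- No ring is formed: the six-membered ring is bought intact in 2.

Assumption: the target, 3-nonadecylcyclohex-2-en-1-one (C25H46O), has no stereocentre, so there is no configuration to control; the route has only two steps, so the risk ranking covers both rather than three.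

**Step 1**
Reactants: 1 1-bromononadecane; 2 cyclohex-2-en-1-one
Product: 5 1-nonadecylcyclohex-2-en-1-ol (racemic), via nonadecylmagnesium bromide 3 (not isolated), via bromomagnesium 1-nonadecylcyclohex-2-en-1-olate 4 (not isolated)
Conditions: 1 (1.2 equiv), Mg turnings (1.5 equiv), I2 (cat.), THF, 45 °C; then 2 (1.0 equiv), THF, −20 → 0 °C; sat. aq NH4Cl, 0 °C; chromatography on Et3N-washed SiO2
Reagents that add atoms: none
Why: Copper-free primary alkyl Grignard reagents attack the carbonyl carbon of cyclohex-2-en-1-one in THF at low temperature (Grignard 1,2-addition), and the mild NH4Cl quench keeps the acid-labile tertiary allylic alcohol intact; the new centre is racemic and is erased in step 2.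

**Step 2**
Reactants: 5 1-nonadecylcyclohex-2-en-1-ol (racemic)
Product: 8 3-nonadecylcyclohex-2-en-1-one, via oxovanadium bis(triphenylsilanolate) 1-nonadecylcyclohex-2-en-1-olate 6 (not isolated), via oxovanadium bis(triphenylsilanolate) 3-nonadecylcyclohex-2-en-1-olate 7 (not isolated)
Conditions: OV(OSiPh3)3 (5 mol%), Et3N (10 mol%), O2 (1 atm), 4 Å MS, ClCH2CH2Cl (0.2 M), 60 °C
Reagents that add atoms: dioxygen, O=O
Why: Proposed new method: a tandem oxo-transposition/aerobic dehydrogenation on one pentavalent vanadium centre, in which alcohol exchange on OV(OSiPh3)3 gives vanadate ester 6, whose V=O oxygen attacks C3 through a six-membered chair [3,3] transition state to form the new C3–O bond and move the alkene to C1=C2 (7); 7, unlike 6, has a hydrogen on the carbinol carbon, so Et3N-assisted two-electron dehydrogenation releases conjugated enone 8 and trivalent vanadium, which O2 returns to the pentavalent oxo state (refilling the V=O oxygen that is handed to C3), and because tertiary ester 6 cannot be oxidised the reversible shift is drained only through 7; the closest known reaction types are the oxovanadium-catalysed 1,3-transposition of allylic alcohols, the base-assisted aerobic oxidation of allylic alcohols by oxovanadium alkoxides, and the stoichiometric Babler–Dauben oxidative transposition with hexavalent chromium; no stereocentre is formed.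

**Compound list**
1 | 1-bromononadecane | CCCCCCCCCCCCCCCCCCCBr | starting material
2 | cyclohex-2-en-1-one | O=C1C=CCCC1 | starting material
3 | nonadecylmagnesium bromide (C19H39MgBr) | CCCCCCCCCCCCCCCCCCC[Mg]Br | intermediate
4 | bromomagnesium 1-nonadecylcyclohex-2-en-1-olate (racemic) | CCCCCCCCCCCCCCCCCCCC1(O[Mg]Br)C=CCCC1 | intermediate
5 | 1-nonadecylcyclohex-2-en-1-ol (racemic) | CCCCCCCCCCCCCCCCCCCC1(O)C=CCCC1 | intermediate
6 | oxovanadium bis(triphenylsilanolate) 1-nonadecylcyclohex-2-en-1-olate (racemic; pentavalent vanadium) | CCCCCCCCCCCCCCCCCCCC1(O[V](=O)(O[Si](c2ccccc2)(c2ccccc2)c2ccccc2)O[Si](c2ccccc2)(c2ccccc2)c2ccccc2)C=CCCC1 | intermediate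
7 | oxovanadium bis(triphenylsilanolate) 3-nonadecylcyclohex-2-en-1-olate (racemic; pentavalent vanadium) | CCCCCCCCCCCCCCCCCCCC1=CC(O[V](=O)(O[Si](c2ccccc2)(c2ccccc2)c2ccccc2)O[Si](c2ccccc2)(c2ccccc2)c2ccccc2)CCC1 | intermediate
8 | 3-nonadecylcyclohex-2-en-1-one | CCCCCCCCCCCCCCCCCCCC1=CC(=O)CCC1 | target

**Totals**
Total step count: 2. Longest linear sequence: 2 steps.

**Steps most likely to fail**

1. Step 2 (the proposed new step). The [3,3] shift on this ligand set may need more than 60 °C, where 5 can dehydrate to a 1,3-diene. The dehydrogenation of 7 may be slow. A vanadium peroxo species formed on reoxidation could epoxidise 5. The fallback uses known chemistry, sets out from 5 and comes back at 8. Stir 5 with pyridinium chlorochromate [C5H5NH][CrO3Cl] (2 equiv) and Celite in CH2Cl2 at room temperature. The chromate ester of the tertiary alcohol undergoes the [3,3] shift and the transposed secondary chromate ester collapses to 8 (Babler–Dauben oxidation). This replaces the catalytic aerobic relay with stoichiometric hexavalent chromium and makes no new compound (F0).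

2. Step 1. The risks are Wurtz coupling while 3 is formed, conjugate addition to or enolisation of 2, and loss of acid-labile 5 on silica. The fallback sets out from 3 and comes back at 8. Add 3 to 3-ethoxycyclohex-2-en-1-one F1 in THF at 0 °C to give 3-ethoxy-1-nonadecylcyclohex-2-en-1-ol F2 as its bromomagnesium alkoxide, which is not isolated. Then stir with 1 M aq HCl at room temperature. Ionisation of the tertiary hydroxyl, hydrolysis of the resulting oxocarbenium ion and loss of ethanol give 8 directly (Stork–Danheiser alkylative carbonyl transposition). The vinylogous ester cannot undergo conjugate addition, 5 is never handled, and step 2 is not needed on this path.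

**Further compounds**
F1 | step 1 | 3-ethoxycyclohex-2-en-1-one | CCOC1=CC(=O)CCC1
F2 | step 1 | 3-ethoxy-1-nonadecylcyclohex-2-en-1-ol (racemic) | CCCCCCCCCCCCCCCCCCCC1(O)C=C(OCC)CCC1
F0 | step 2 | none | none
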